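**Plan**
1. Retrosynthesis: cut the C3–C1' bond between ring C and ring B together with the O1–C2 bond of the pyranone; then remove C2 (a one-carbon unit) from the acetyl group; then cut the 8-OMe C–O bond and the acetyl–arene bond, back to 3,4,5-trimethoxyphenol.
2. Enabling feature: opened at O1–C2, ring C is an o-hydroxyaryl enaminone whose α-carbon (future C3) is a nucleophilic, radical-accepting vinylogous-amide carbon, and the ring-A hydroxyl (future O1) sits where it can trap the iminium carbon (future C2) that the coupling creates.
3. Forward: ring A is completed first (acylation, bromination, methoxylation, enaminone); ring B arrives as an aryl radical generated at the carbon that carried N2+, so its 1,2,3-pattern is fixed by the starting nitrophenol; ring C closes last, in the same flask as the C3–C1' bond.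
4. One BCl3 operation then frees both 5-OH (peri-chelation) and 3'-OH (benzyl ether).
5. Stereochemistry: none to set; the target is planar and achiral.

Key step: step 8

Remark: the target has no stereocentre, and its C3–C1' axis (a single ortho substituent on ring B) rotates freely, so it exists as one achiral compound and no enantiocontrol is needed.

**Route**

Step 1
Reactants: 1 3,4,5-trimethoxyphenol
Product: 2 1-(2-hydroxy-4,5,6-trimethoxyphenyl)ethan-1-one
Conditions: AcOH (acyl donor and solvent), BF3·OEt2 (promoter), 90 °C; H2O quench
Reagents that add atoms: acetic acid, CC(=O)O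
Why: BF3-promoted Friedel–Crafts C-acylation of the activated phenol should occur at one of the two equivalent positions ortho to OH, and chelation of the product should stop a second acylation.

Step 2
Reactants: 2 1-(2-hydroxy-4,5,6-trimethoxyphenyl)ethan-1-one
Product: 3 1-(3-bromo-2-hydroxy-4,5,6-trimethoxyphenyl)ethan-1-one
Conditions: NBS (1.05 equiv), MeCN, 0 °C to rt, dark
Reagents that add atoms: N-bromosuccinimide, O=C1CCC(=O)N1Br
Why: Electrophilic aromatic bromination should take the single free ring position, which is ortho to the phenol OH and far more nucleophilic than the enol of the hydrogen-bonded acetyl group.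

Step 3
Reactants: 3 1-(3-bromo-2-hydroxy-4,5,6-trimethoxyphenyl)ethan-1-one
Product: 4 1-(2-hydroxy-3,4,5,6-tetramethoxyphenyl)ethan-1-one
Conditions: NaOMe (excess), CuBr (cat.), DMF–MeOH, 110 °C; aq. HCl work-up
Reagents that add atoms: sodium methoxide, C[O-].[Na+]
Why: Copper(I)-catalysed Ullmann-type methoxylation of an aryl bromide lying ortho to a phenoxide is a standard conversion of bromophenols into methoxyphenols, and the phenoxide character of the substrate should disfavour aldol chemistry at the acetyl group.

Step 4
Reactants: 4 1-(2-hydroxy-3,4,5,6-tetramethoxyphenyl)ethan-1-one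
Product: 5 (E)-3-(dimethylamino)-1-(2-hydroxy-3,4,5,6-tetramethoxyphenyl)prop-2-en-1-one
Conditions: DMF dimethyl acetal (3 equiv), toluene, 100 °C
Reagents that add atoms: N,N-dimethylformamide dimethyl acetal, COC(OC)N(C)C
Why: Condensation of the acetyl CH3 with the amide acetal (enaminone formation) should give the E-enaminone, whose OH···O=C hydrogen bond protects the phenol from methylation and from premature cyclisation.

Step 5
Reactants: 6 2-methoxy-3-nitrophenol
Product: 7 1-(benzyloxy)-2-methoxy-3-nitrobenzene
Conditions: BnBr, K2CO3, DMF, rt
Reagents that add atoms: benzyl bromide, BrCc1ccccc1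
Why: Williamson O-benzylation of the only acidic OH should be clean, and the benzyl group shields the future 3'-oxygen from azo coupling and oxidation in the later steps.

Step 6
Reactants: 7 1-(benzyloxy)-2-methoxy-3-nitrobenzene
Product: 8 3-(benzyloxy)-2-methoxyaniline
Conditions: Fe powder, AcOH–EtOH, 70 °C
Reagents that add atoms: none
Why: Béchamp-type iron/acid reduction of the nitro group should leave the benzyl ether intact, which hydrogenation over palladium would not.

Step 7
Reactants: 8 3-(benzyloxy)-2-methoxyaniline
Product: 9 3-(benzyloxy)-2-methoxybenzenediazonium tetrafluoroborate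
Conditions: t-BuONO, 48% aq. HBF4, EtOH, 0 °C; precipitation with Et2O; used cold and promptly
Reagents that add atoms: tert-butyl nitrite, CC(C)(C)ON=O; tetrafluoroboric acid, [H+].F[B-](F)(F)F
Why: Diazotisation of the aniline with a non-nucleophilic counter-ion should give an isolable salt that carries its leaving group exactly on the future C1'.

Step 8
Reactants: 5 (E)-3-(dimethylamino)-1-(2-hydroxy-3,4,5,6-tetramethoxyphenyl)prop-2-en-1-one; 9 3-(benzyloxy)-2-methoxybenzenediazonium tetrafluoroborate
Product: 11 3-[3-(benzyloxy)-2-methoxyphenyl]-5,6,7,8-tetramethoxy-4H-chromen-4-one, via 2-(dimethylamino)chromanone aminal 10 (not isolated)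
Conditions: 9 (1.5 equiv, added in portions), Ru(bpy)3Cl2·6H2O (1 mol %), degassed DMSO, blue LEDs (450 nm), 20 °C, no added base
Reagents that add atoms: none
Why: Single-electron reduction of 9 by the photoexcited Ru(II) complex releases N2 and an aryl σ-radical, which adds to the enaminone α-carbon (electrophilic radical, enamine-type carbon) to give an N-stabilised α-amino radical that is oxidised by Ru(III), or by 9 in a chain, to an iminium ion. The closest known reaction type is the visible-light Meerwein-type arylation–annulation of o-hydroxyaryl enaminones with aryl onium salts to give isoflavones. Ring C closes by 6-exo-trig attack of the phenolic oxygen on the iminium carbon to give aminal 10, and E1cB loss of dimethylamine then forms the C2=C3 double bond. Both sp3 centres of 10 are destroyed in that elimination, so no stereocontrol is required. The step needs C–C bond formation at the α-carbon in preference to ionic azo coupling or triazene formation, which a low standing concentration of 9, continuous irradiation and the absence of free amine should favour; the site of the new bond on ring B is fixed because the radical is born at the carbon that carried N2+.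

Step 9
Reactants: 11 3-[3-(benzyloxy)-2-methoxyphenyl]-5,6,7,8-tetramethoxy-4H-chromen-4-one
Product: 12 5-hydroxy-3-(3-hydroxy-2-methoxyphenyl)-6,7,8-trimethoxy-4H-chromen-4-one
Conditions: BCl3 (1 M in CH2Cl2, 5 equiv), pentamethylbenzene (3 equiv), CH2Cl2, −78 °C to 0 °C; aq. NaHCO3 work-up
Reagents that add atoms: none
Why: BCl3 should cleave the benzyl ether at low temperature (benzyl cation trapped by pentamethylbenzene in a Friedel–Crafts alkylation) and, on warming, the one methyl ether whose oxygen can chelate boron together with the C4 carbonyl (peri 5-OMe), while the non-chelating 6-, 7-, 8- and 2'-methyl ethers should survive.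

**Compound list**
1 | 3,4,5-trimethoxyphenol | COc1cc(O)cc(OC)c1OC | starting material
2 | 1-(2-hydroxy-4,5,6-trimethoxyphenyl)ethan-1-one | CC(=O)c1c(O)cc(OC)c(OC)c1OC | intermediate
3 | 1-(3-bromo-2-hydroxy-4,5,6-trimethoxyphenyl)ethan-1-one | CC(=O)c1c(O)c(Br)c(OC)c(OC)c1OC | intermediate
4 | 1-(2-hydroxy-3,4,5,6-tetramethoxyphenyl)ethan-1-one | CC(=O)c1c(O)c(OC)c(OC)c(OC)c1OC | intermediate
5 | (E)-3-(dimethylamino)-1-(2-hydroxy-3,4,5,6-tetramethoxyphenyl)prop-2-en-1-one | CN(C)/C=C/C(=O)c1c(O)c(OC)c(OC)c(OC)c1OC | intermediate
6 | 2-methoxy-3-nitrophenol | COc1c(O)cccc1[N+](=O)[O-] | starting material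
7 | 1-(benzyloxy)-2-methoxy-3-nitrobenzene | COc1c(OCc2ccccc2)cccc1[N+](=O)[O-] | intermediate
8 | 3-(benzyloxy)-2-methoxyaniline | COc1c(OCc2ccccc2)cccc1N | intermediate
9 | 3-(benzyloxy)-2-methoxybenzenediazonium tetrafluoroborate | COc1c(OCc2ccccc2)cccc1[N+]#N.F[B-](F)(F)F | intermediate
10 | 3-[3-(benzyloxy)-2-methoxyphenyl]-2-(dimethylamino)-5,6,7,8-tetramethoxy-2,3-dihydro-4H-chromen-4-one (diastereomer mixture, not isolated) | CN(C)C1Oc2c(OC)c(OC)c(OC)c(OC)c2C(=O)C1c1cccc(OCc2ccccc2)c1OC | intermediate
11 | 3-[3-(benzyloxy)-2-methoxyphenyl]-5,6,7,8-tetramethoxy-4H-chromen-4-one | COc1c(OCc2ccccc2)cccc1-c1coc2c(OC)c(OC)c(OC)c(OC)c2c1=O | intermediate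
12 | 5-hydroxy-3-(3-hydroxy-2-methoxyphenyl)-6,7,8-trimethoxy-4H-chromen-4-one (5,3'-dihydroxy-6,7,8,2'-tetramethoxyisoflavone) | COc1c(O)cccc1-c1coc2c(OC)c(OC)c(OC)c(O)c2c1=O | target

**Totals**
Total step count: 9.
Longest linear sequence: 6 steps (1, 2, 3, 4, 8, 9); the ring-B branch (5, 6, 7) joins at step 8.

**Steps most likely to fail**

Step 8. The ionic azo coupling of the diazonium ion at the enaminone α-carbon, triazene formation with liberated amine, or hydrogen abstraction by the aryl radical may outrun the radical C-arylation. The fallback makes the same bond by Suzuki–Miyaura coupling; it sets out from 5 (and from 8 for the boron partner) and returns at 11. Enaminone 5 would be treated with I2 in CHCl3 at rt, where iodination at the α-carbon triggers cyclisation and loss of dimethylamine, to give 3-iodo-5,6,7,8-tetramethoxy-4H-chromen-4-one F1. Aniline 8 would be converted by a Sandmeyer-type borylation (t-BuONO, B2pin2, MeCN, rt) into 2-[3-(benzyloxy)-2-methoxyphenyl]-4,4,5,5-tetramethyl-1,3,2-dioxaborolane F2. Coupling of F1 and F2 with Pd(dppf)Cl2 and K2CO3 in dioxane–H2O at 80 °C should give 11.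

Step 3. Substitution at the C–Br bond, which is flanked on both sides by oxygen substituents, may be slow, so that protodebromination and base-induced condensation of the acetyl group compete. The fallback installs the oxygen by formylation and oxidation instead of substitution; it sets out from 2 and returns at 4. Duff formylation of 2 (hexamethylenetetramine, TFA, 80 °C, then aqueous acid) at the one free position ortho to OH should give 3-acetyl-2-hydroxy-4,5,6-trimethoxybenzaldehyde F3. Dakin oxidation (H2O2, aq. NaOH, 0 °C to rt), which is faster for the aldehyde than for the ketone, should give 1-(2,3-dihydroxy-4,5,6-trimethoxyphenyl)ethan-1-one F4. Methylation of the dianion of F4 (NaH 2.2 equiv, MeI 1 equiv, DMSO, rt) should occur at the 3-oxide, which is not conjugated to the acetyl group, to give 4.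

Step 9. Over-cleavage may occur at the 6-OMe next to the boron-bound 5-oxygen or at the 2'-OMe next to the freed 3'-oxygen, or the 5-O-demethylation may stay incomplete at the temperature that spares the other ethers. The fallback separates the two unmaskings with orthogonal reagents; it sets out from 11 and returns at 12. Hydrogenolysis of 11 (H2 1 atm, Pd/C, EtOAc–MeOH, rt, stopped at consumption of 11 to spare the C2=C3 bond) should give 3-(3-hydroxy-2-methoxyphenyl)-5,6,7,8-tetramethoxy-4H-chromen-4-one F5. Treatment of F5 with anhydrous AlCl3 in MeCN (rt to 50 °C, then dilute HCl), a reagent known for selective peri-demethylation of 5-methoxy-4-chromenones, should give 12.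

**Further compounds**
F1 | step 8 | 3-iodo-5,6,7,8-tetramethoxy-4H-chromen-4-one | O=c1c(I)coc2c(OC)c(OC)c(OC)c(OC)c12
F2 | step 8 | 2-[3-(benzyloxy)-2-methoxyphenyl]-4,4,5,5-tetramethyl-1,3,2-dioxaborolane | COc1c(OCc2ccccc2)cccc1B1OC(C)(C)C(C)(C)O1
F3 | step 3 | 3-acetyl-2-hydroxy-4,5,6-trimethoxybenzaldehyde | CC(=O)c1c(O)c(C=O)c(OC)c(OC)c1OC
F4 | step 3 | 1-(2,3-dihydroxy-4,5,6-trimethoxyphenyl)ethan-1-one | CC(=O)c1c(O)c(O)c(OC)c(OC)c1OC
F5 | step 9 | 3-(3-hydroxy-2-methoxyphenyl)-5,6,7,8-tetramethoxy-4H-chromen-4-one | COc1c(O)cccc1-c1coc2c(OC)c(OC)c(OC)c(OC)c2c1=O
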